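**Retrosynthetic overview**

1. Locants: ring A with C7–C9 is the etherified guaiacyl half of the furofuran, ring B with C7'–C9' is the free-phenol half, and ring C with C7''–C9'' is the arylglycerol unit. The last step is only a global desilylation.
2. Key disconnection: C8–C8' and C7–O(C9') are cut together. This opens both oxolanes of the 3,7-dioxabicyclo[3.3.0]octane to an acyclic (E)-cinnamyl ether of an aryl oxiranyl carbinol, an isomer of the product. In the forward direction the oxolane O/C7'/C8'/C8/C9 closes first (radical) and the oxolane O/C9'/C8'/C8/C7 second (polar).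
3. Enabling feature: in the core, O–C9'–C8' is an opened oxirane. C8' is joined to the C8=C7 styrene through the three atoms C7'–O–C9, which is a 5-hexenyl radical array. C7 is benzylic to the electron-rich 4-alkoxy-3-methoxyphenyl ring A, so its radical is stabilised, can be oxidised, and lies within five-ring reach of that same oxygen.
4. Stereochemistry: only C7' of the core is set by catalysis (Sharpless kinetic resolution). C8', C8 and C7 are relayed from it in the key step, and the oxirane stereocentre is erased.
5. The precursor comes from cross metathesis of the allyl ether of the epoxy alcohol with an isoeugenol-derived propenylarene. Its erythro C7''/C8'' pair stems from an Evans syn aldol followed by Mitsunobu inversion at C7''. Silylated vanillin serves twice (rings B and C).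

Key step: step 14

Remark: commercial (E)-isoeugenol is assumed; its alkene geometry has no bearing on the route because the CH–CH3 terminus leaves as propene in step 13.
Abbreviations: TIPS = triisopropylsilyl, TBS = tert-butyldimethylsilyl, Cp = cyclopentadienyl (C5H5).

**Step 1**
Reactants: 1 vanillin (4-hydroxy-3-methoxybenzaldehyde)
Product: 2 3-methoxy-4-(triisopropylsilyloxy)benzaldehyde
Conditions: iPr3SiCl, imidazole, DMF, rt
Reagents that add atoms: triisopropylsilyl chloride CC(C)[Si](Cl)(C(C)C)C(C)C
Why: Imidazole-promoted O-silylation of a phenol, a routine protection; the bulky TIPS ether is chosen because it should resist the alkoxide, hydride and Lewis-acid conditions ahead and still leave with fluoride in the last step.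

**Step 2**
Reactants: 2 3-methoxy-4-(triisopropylsilyloxy)benzaldehyde
Product: 3 rac-1-[3-methoxy-4-(triisopropylsilyloxy)phenyl]prop-2-en-1-ol
Conditions: CH2=CHMgBr, THF, −78 to 0 °C; aq. NH4Cl
Reagents that add atoms: vinylmagnesium bromide C=C[Mg]Br
Why: Grignard 1,2-addition to a non-enolisable aldehyde should give the racemic aryl vinyl carbinol, whose carbinol carbon becomes C7' and is resolved in the next step.

**Step 3**
Reactants: 3 rac-1-[3-methoxy-4-(triisopropylsilyloxy)phenyl]prop-2-en-1-ol
Product: 4 (S)-[3-methoxy-4-(triisopropylsilyloxy)phenyl][(2R)-oxiran-2-yl]methanol (erythro epoxy alcohol)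
Conditions: Ti(OiPr)4 (cat.), L-(+)-diisopropyl tartrate, tBuOOH (0.45 equiv), 4 Å molecular sieves, CH2Cl2, −20 °C
Reagents that add atoms: tert-butyl hydroperoxide CC(C)(C)OO
Why: Sharpless kinetic resolution: with L-(+)-diisopropyl tartrate the (R)-carbinol is the fast-reacting enantiomer and is epoxidised to the erythro epoxy alcohol (the carbinol descriptor changes to S only because the priorities change), so a deficit of oxidant should give 4 in high enantiomeric purity and leave the (S)-carbinol behind, which fixes C7' by catalysis.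

**Step 4**
Reactants: 4 (S)-[3-methoxy-4-(triisopropylsilyloxy)phenyl][(2R)-oxiran-2-yl]methanol
Product: 5 (2R)-2-{(S)-(allyloxy)[3-methoxy-4-(triisopropylsilyloxy)phenyl]methyl}oxirane
Conditions: NaH, allyl bromide, Bu4NI (cat.), THF, 0 °C to rt
Reagents that add atoms: allyl bromide C=CCBr
Why: Williamson etherification of the sodium alkoxide with a highly reactive allylic bromide at low temperature in an aprotic medium, where O-alkylation should outrun Payne rearrangement and the C7' configuration is not touched.

**Step 5**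
Reactants: 6 (E)-isoeugenol (2-methoxy-4-[(E)-prop-1-enyl]phenol)
Product: 7 {2-methoxy-4-[(E)-prop-1-enyl]phenoxy}acetic acid
Conditions: ClCH2CO2H, NaOH, H2O, reflux; then HCl
Reagents that add atoms: chloroacetic acid OC(=O)CCl
Why: Williamson-type O-alkylation of the phenolate with chloroacetate, the classical route to aryloxyacetic acids, which leaves the propenyl group untouched.

**Step 6**
Reactants: 7 {2-methoxy-4-[(E)-prop-1-enyl]phenoxy}acetic acid; 8 (R)-4-benzyl-1,3-oxazolidin-2-one
Product: 10 (R)-4-benzyl-3-({2-methoxy-4-[(E)-prop-1-enyl]phenoxy}acetyl)-1,3-oxazolidin-2-one, via mixed pivalic anhydride 9 (not isolated)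
Conditions: tBuCOCl, Et3N, THF, −20 °C; then 8, LiCl, −20 °C to rt
Reagents that add atoms: none
Why: Standard loading of an Evans auxiliary: the mixed pivalic anhydride is attacked at its less hindered carbonyl by the oxazolidinone activated by LiCl and Et3N.

**Step 7**
Reactants: 10 (R)-4-benzyl-3-({2-methoxy-4-[(E)-prop-1-enyl]phenoxy}acetyl)-1,3-oxazolidin-2-one; 2 3-methoxy-4-(triisopropylsilyloxy)benzaldehyde
Product: 12 (R)-4-benzyl-3-[(2R,3S)-3-hydroxy-3-[3-methoxy-4-(triisopropylsilyloxy)phenyl]-2-{2-methoxy-4-[(E)-prop-1-enyl]phenoxy}propanoyl]-1,3-oxazolidin-2-one (syn aldol), via Z-dibutylboron enolate 11 (not isolated)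
Conditions: Bu2BOTf, Et3N, CH2Cl2, −78 to 0 °C; then 2, −78 to 0 °C; pH 7 buffer, MeOH, H2O2, 0 °C
Reagents that add atoms: none
Why: Evans syn aldol: soft enolisation gives the Z boron enolate, which adds to the aldehyde through a Zimmerman–Traxler chair on the face opposite to the benzyl group of the (R)-auxiliary, so that C8'' is set in its final sense and C7'' as its epimer (threo pair), a reaction type known for aryloxyacetyl imides and alkoxybenzaldehydes.

**Step 8**
Reactants: 12 syn aldol adduct
Product: 13 (1S,2S)-1-[3-methoxy-4-(triisopropylsilyloxy)phenyl]-2-{2-methoxy-4-[(E)-prop-1-enyl]phenoxy}propane-1,3-diol (threo diol)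
Conditions: LiBH4, MeOH (1 equiv), THF, 0 °C
Reagents that add atoms: none
Why: Reductive cleavage of the N-acyl oxazolidinone with LiBH4 attacks the more electrophilic exocyclic carbonyl, frees the auxiliary for reuse and leaves both stereocentres, the silyl ether and the alkene untouched (the descriptor at C8'' changes from R to S only through the priority change).

**Step 9**
Reactants: 13 threo diol
Product: 14 (1S,2S)-3-(tert-butyldimethylsilyloxy)-1-[3-methoxy-4-(triisopropylsilyloxy)phenyl]-2-{2-methoxy-4-[(E)-prop-1-enyl]phenoxy}propan-1-ol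
Conditions: tBuMe2SiCl (1.05 equiv), imidazole, CH2Cl2, 0 °C
Reagents that add atoms: tert-butyldimethylsilyl chloride CC(C)(C)[Si](C)(C)Cl
Why: Selective silylation of the primary C9'' hydroxyl over the hindered secondary benzylic one with about one equivalent of silyl chloride at low temperature.

**Step 10**
Reactants: 14 threo C9''-TBS ether
Product: 15 (1R,2S)-3-(tert-butyldimethylsilyloxy)-1-[3-methoxy-4-(triisopropylsilyloxy)phenyl]-2-{2-methoxy-4-[(E)-prop-1-enyl]phenoxy}propyl 4-nitrobenzoate (erythro)
Conditions: 4-nitrobenzoic acid, PPh3, diisopropyl azodicarboxylate, toluene, −10 °C to rt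
Reagents that add atoms: 4-nitrobenzoic acid OC(=O)c1ccc(cc1)[N+](=O)[O-]
Why: Mitsunobu inversion: the carboxylate displaces the oxyphosphonium group at C7'' in an SN2 process, which turns the threo (7''S,8''S) into the erythro (7''R,8''S) series, a tactic known for arylglycerol β-aryl ethers, and the acidic 4-nitrobenzoic acid in a non-polar solvent at low temperature should suppress ionisation.

**Step 11**
Reactants: 15 erythro 4-nitrobenzoate
Product: 16 (1R,2S)-3-(tert-butyldimethylsilyloxy)-1-[3-methoxy-4-(triisopropylsilyloxy)phenyl]-2-{2-methoxy-4-[(E)-prop-1-enyl]phenoxy}propan-1-ol (erythro)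
Conditions: iBu2AlH, CH2Cl2, −78 °C; aq. potassium sodium tartrate
Reagents that add atoms: none
Why: Reductive ester cleavage with iBu2AlH at low temperature breaks the acyl–oxygen bond, so C7'' keeps its configuration, and it avoids a basic methanolysis that could endanger the phenolic silyl ether.

**Step 12**
Reactants: 16 erythro alcohol
Product: 17 propenylarene with ring A = 3-methoxy-4-{[(1R,2S)-1,3-bis(tert-butyldimethylsilyloxy)-1-[3-methoxy-4-(triisopropylsilyloxy)phenyl]propan-2-yl]oxy}phenyl carrying an (E)-prop-1-enyl group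
Conditions: tBuMe2SiOTf, 2,6-lutidine, CH2Cl2, −78 to 0 °C
Reagents that add atoms: tert-butyldimethylsilyl trifluoromethanesulfonate CC(C)(C)[Si](C)(C)OS(=O)(=O)C(F)(F)F
Why: Silylation of the hindered secondary alcohol with the silyl triflate and a non-nucleophilic base, so that all hydroxyl groups carry fluoride-labile groups.

**Step 13**
Reactants: 17 propenylarene; 5 allyl ether of the epoxy alcohol
Product: 18 (2R)-2-[(S)-{[(E)-3-(ring A)prop-2-enyl]oxy}[3-methoxy-4-(triisopropylsilyloxy)phenyl]methyl]oxirane (ring A as in 17)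
Conditions: RuCl2(H2IMes)(=CH-C6H4-2-OiPr) (second-generation Hoveyda–Grubbs catalyst, 5 mol %), 5 (2 equiv), 1,4-benzoquinone (10 mol %), CH2Cl2, 40 °C
Reagents that add atoms: none
Why: Olefin cross metathesis between a terminal allyl ether and an electron-rich β-methylstyrene, driven by loss of propene, in which the conjugated (E)-cinnamyl ether is the thermodynamically favoured product and the excess of the simpler partner 5 together with benzoquinone should hold back self-metathesis losses and double-bond migration.

**Step 14**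
Reactants: 18 epoxy (E)-cinnamyl ether
Product: 21 tetrasilylated target [(1R,3aS,4R,6aS)-1-(ring A)-4-[3-methoxy-4-(triisopropylsilyloxy)phenyl]tetrahydro-1H,3H-furo[3,4-c]furan], via bis-titanated oxolane 19 (not isolated), via benzylic iodide 20 (not isolated)
Conditions: Cp2TiCl2 (2.5 equiv), Zn dust, THF, rt, decanted from Zn and added slowly to 18, THF, rt; then I2 (1.5 equiv), rt to 40 °C; aq. Na2S2O3
Reagents that add atoms: none
Why: Cp2TiCl, a trivalent titanium single-electron reductant, binds the oxirane oxygen and cleaves the C8'–O bond homolytically towards the more substituted carbon, the secondary C8' radical adds to the tethered styrene and makes C8'–C8, a second Cp2TiCl captures the ring-A benzylic C7 radical (19), iodine converts the C7–Ti bond into a benzylic iodide (20), and the titanium alkoxide on C9' displaces it to make O–C7, so that the substrate is isomerised in one flask. The closest known reaction type is the titanocene-chloride epoxide-opening radical cyclisation of aryl(cinnamyloxy)methyl oxiranes with iodine as terminating oxidant, a radical-polar crossover established for 2,6-diaryl-3,7-dioxabicyclo[3.3.0]octane lignans. The first oxolane (O, C7', C8', C8, C9) closes 5-exo-trig by the radical, and the second (O, C9', C8', C8, C7) closes 5-exo-tet by the alkoxide on the iodide or, after its ionisation, on the p-alkoxybenzyl cation. C8' and C8 are controlled by C7' through a chair-like Beckwith–Houk transition state with ring B pseudo-equatorial, which places the CH2O–Ti group on C8' trans to ring B and cis to the new C8–C7 branch (the relation that lets the bicycle form), while C7 is controlled by the cis-fused bicycle, since the easily ionised electron-rich iodide lets ring A settle on the convex (exo) face whatever the configuration of 20. The step needs regioselective oxirane opening (secured by the greater stability of the secondary radical), cyclisation faster than capture of the C8' radical by titanium (secured by the fast styrene acceptor, slow addition and dilution) and chemoselectivity (18 holds one oxirane and one alkene, and silyl and aryl ethers are inert to Cp2TiCl and to I2 in THF). The oxirane stereocentre is erased in the radical, so only C7' has to be enantiopure.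

**Step 15**
Reactants: 21 tetrasilylated target
Product: 22 target, (7''R,8''S)-erythro-guaiacylglycerol 8''-O-4 ether of (7R,8S,7'R,8'S)-pinoresinol
Conditions: Bu4NF, AcOH, THF, 0 °C to rt
Reagents that add atoms: none
Why: Fluoride-mediated cleavage of the two alkyl and the two aryl silyl ethers, with acetic acid as buffer to keep the freed phenols protonated, so that neither quinone methide formation at C7'' nor epimerisation of the benzylic centres of the furofuran should occur.

**Compound list**

1 | vanillin (4-hydroxy-3-methoxybenzaldehyde) | COc1cc(C=O)ccc1O | starting material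
2 | 3-methoxy-4-(triisopropylsilyloxy)benzaldehyde | COc1cc(C=O)ccc1O[Si](C(C)C)(C(C)C)C(C)C | intermediate
3 | rac-1-[3-methoxy-4-(triisopropylsilyloxy)phenyl]prop-2-en-1-ol | COc1cc(C(O)C=C)ccc1O[Si](C(C)C)(C(C)C)C(C)C | intermediate
4 | (S)-[3-methoxy-4-(triisopropylsilyloxy)phenyl][(2R)-oxiran-2-yl]methanol | O[C@H]([C@H]1CO1)c1ccc(O[Si](C(C)C)(C(C)C)C(C)C)c(OC)c1 | intermediate
5 | (2R)-2-{(S)-(allyloxy)[3-methoxy-4-(triisopropylsilyloxy)phenyl]methyl}oxirane | C=CCO[C@H]([C@H]1CO1)c1ccc(O[Si](C(C)C)(C(C)C)C(C)C)c(OC)c1 | intermediate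
6 | (E)-isoeugenol | COc1cc(/C=C/C)ccc1O | starting material
7 | {2-methoxy-4-[(E)-prop-1-enyl]phenoxy}acetic acid | COc1cc(/C=C/C)ccc1OCC(=O)O | intermediate
8 | (R)-4-benzyl-1,3-oxazolidin-2-one | O=C1N[C@H](Cc2ccccc2)CO1 | starting material
9 | {2-methoxy-4-[(E)-prop-1-enyl]phenoxy}acetic pivalic anhydride (not isolated) | COc1cc(/C=C/C)ccc1OCC(=O)OC(=O)C(C)(C)C | intermediate
10 | (R)-4-benzyl-3-({2-methoxy-4-[(E)-prop-1-enyl]phenoxy}acetyl)-1,3-oxazolidin-2-one | COc1cc(/C=C/C)ccc1OCC(=O)N1[C@H](Cc2ccccc2)COC1=O | intermediate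
11 | Z-dibutylboron enolate of 10 (not isolated) | CCCCB(CCCC)O/C(=C\Oc1ccc(/C=C/C)cc1OC)N1[C@H](Cc2ccccc2)COC1=O | intermediate
12 | (2R,3S) syn aldol imide | COc1cc([C@H](O)[C@H](C(=O)N2[C@H](Cc3ccccc3)COC2=O)Oc2ccc(/C=C/C)cc2OC)ccc1O[Si](C(C)C)(C(C)C)C(C)C | intermediate
13 | (1S,2S) threo 1,3-diol | COc1cc([C@H](O)[C@H](CO)Oc2ccc(/C=C/C)cc2OC)ccc1O[Si](C(C)C)(C(C)C)C(C)C | intermediate
14 | (1S,2S) threo alcohol, C9''-OTBS | COc1cc([C@H](O)[C@H](CO[Si](C)(C)C(C)(C)C)Oc2ccc(/C=C/C)cc2OC)ccc1O[Si](C(C)C)(C(C)C)C(C)C | intermediate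
15 | (1R,2S) erythro 4-nitrobenzoate | COc1cc([C@@H](OC(=O)c2ccc(cc2)[N+](=O)[O-])[C@H](CO[Si](C)(C)C(C)(C)C)Oc2ccc(/C=C/C)cc2OC)ccc1O[Si](C(C)C)(C(C)C)C(C)C | intermediate
16 | (1R,2S) erythro alcohol, C9''-OTBS | COc1cc([C@@H](O)[C@H](CO[Si](C)(C)C(C)(C)C)Oc2ccc(/C=C/C)cc2OC)ccc1O[Si](C(C)C)(C(C)C)C(C)C | intermediate
17 | (1R,2S) erythro bis-TBS ether, (E)-propenylarene | COc1cc([C@@H](O[Si](C)(C)C(C)(C)C)[C@H](CO[Si](C)(C)C(C)(C)C)Oc2ccc(/C=C/C)cc2OC)ccc1O[Si](C(C)C)(C(C)C)C(C)C | intermediate
18 | epoxy (E)-cinnamyl ether (C7' S, oxirane carbon R, C7'' R, C8'' S) | COc1cc([C@@H](O[Si](C)(C)C(C)(C)C)[C@H](CO[Si](C)(C)C(C)(C)C)Oc2ccc(/C=C/CO[C@H]([C@H]3CO3)c3ccc(O[Si](C(C)C)(C(C)C)C(C)C)c(OC)c3)cc2OC)ccc1O[Si](C(C)C)(C(C)C)C(C)C | intermediate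
19 | bis-titanated oxolane: C7–TiClCp2 and C9'–O–TiClCp2, C7 undefined (not isolated) | COc1cc([C@@H](O[Si](C)(C)C(C)(C)C)[C@H](CO[Si](C)(C)C(C)(C)C)Oc2ccc(C([Ti](Cl)(C3C=CC=C3)C3C=CC=C3)[C@@H]3CO[C@@H](c4ccc(O[Si](C(C)C)(C(C)C)C(C)C)c(OC)c4)[C@@H]3CO[Ti](Cl)(C3C=CC=C3)C3C=CC=C3)cc2OC)ccc1O[Si](C(C)C)(C(C)C)C(C)C | intermediate
20 | benzylic iodide with C9'–O–TiClCp2, C7 undefined (not isolated) | COc1cc([C@@H](O[Si](C)(C)C(C)(C)C)[C@H](CO[Si](C)(C)C(C)(C)C)Oc2ccc(C(I)[C@@H]3CO[C@@H](c4ccc(O[Si](C(C)C)(C(C)C)C(C)C)c(OC)c4)[C@@H]3CO[Ti](Cl)(C3C=CC=C3)C3C=CC=C3)cc2OC)ccc1O[Si](C(C)C)(C(C)C)C(C)C | intermediate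
21 | tetrasilylated target, (7R,8S,7'R,8'S,7''R,8''S) | COc1cc([C@@H](O[Si](C)(C)C(C)(C)C)[C@H](CO[Si](C)(C)C(C)(C)C)Oc2ccc([C@@H]3OC[C@@H]4[C@H]3CO[C@H]4c3ccc(O[Si](C(C)C)(C(C)C)C(C)C)c(OC)c3)cc2OC)ccc1O[Si](C(C)C)(C(C)C)C(C)C | intermediate
22 | CNP0172915.1, (7''R,8''S)-erythro-guaiacylglycerol 8''-O-4 ether of (7R,8S,7'R,8'S)-pinoresinol | COc1cc([C@@H](O)[C@H](CO)Oc2ccc([C@@H]3OC[C@@H]4[C@H]3CO[C@H]4c3ccc(O)c(OC)c3)cc2OC)ccc1O | target

**Step count and risks**

Total step count: 15. Longest linear sequence: 11 steps (6 to 22, steps 5–15).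

**Step 14.** Four things may go wrong:
- capture of the C8' radical by a second titanium centre before ring closure (deoxygenation);
- protonation of the benzyl–titanium bond before iodine reacts;
- iodination of the electron-rich rings;
- poor facial selectivity in the closure at C7.

Fallback: setting out from 18, the two bonds are made in separate operations. The Cp2TiCl cyclisation is run alone and quenched with aqueous NaH2PO4, which should give the (2R,3S,4S)-2-aryl-4-benzyl-3-(hydroxymethyl)oxolane F1. Its C9' hydroxyl is then turned into the alkoxy radical with PhI(OAc)2 and I2 under visible light (Suárez hypoiodite reaction). A 1,5-hydrogen abstraction selects the C7–H bond through a six-membered transition state. Oxidation of the benzylic radical and closure by the same oxygen come back to the route at 21.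

**Step 13.** Self-metathesis of the allyl ether, sluggish turnover of the β-methylstyrene, or migration of the allyl double bond to the enol ether may occur.

Fallback: setting out from 17, the C9–O bond is made by substitution instead of making the alkene by metathesis. Allylic oxidation of the propenyl group with 2,3-dichloro-5,6-dicyano-1,4-benzoquinone in wet dioxane should give the (E)-cinnamaldehyde F2. NaBH4/CeCl3 gives the (E)-cinnamyl alcohol F3, and CBr4/PPh3 gives the (E)-cinnamyl bromide F4, which is used crude. Williamson etherification with the sodium alkoxide of 4 (NaH, THF/DMF, 0 °C) comes back at 18, and step 4 is then not needed.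

**Step 10.** Ionisation of the activated, electron-rich benzylic alcohol may cause loss of stereochemical integrity at C7'', or elimination may compete.

Fallback: setting out from 14, oxidation with Dess–Martin periodinane gives the α-aryloxy ketone F5. Chelation-controlled reduction with Zn(BH4)2 in Et2O at −78 °C follows, with zinc bridging the ketone oxygen and the aryloxy oxygen and hydride arriving from the side of the C8''–H bond. This should give the anti (erythro) alcohol and come back at 16, which also makes step 11 unnecessary.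

**Further compounds**

F1 | step 14 | (2R,3S,4S)-2-[3-methoxy-4-(triisopropylsilyloxy)phenyl]-4-(ring A-methyl)-3-(hydroxymethyl)oxolane | COc1cc([C@@H](O[Si](C)(C)C(C)(C)C)[C@H](CO[Si](C)(C)C(C)(C)C)Oc2ccc(C[C@@H]3CO[C@@H](c4ccc(O[Si](C(C)C)(C(C)C)C(C)C)c(OC)c4)[C@@H]3CO)cc2OC)ccc1O[Si](C(C)C)(C(C)C)C(C)C
F2 | step 13 | (E)-3-(ring A)prop-2-enal | COc1cc([C@@H](O[Si](C)(C)C(C)(C)C)[C@H](CO[Si](C)(C)C(C)(C)C)Oc2ccc(/C=C/C=O)cc2OC)ccc1O[Si](C(C)C)(C(C)C)C(C)C
F3 | step 13 | (E)-3-(ring A)prop-2-en-1-ol | COc1cc([C@@H](O[Si](C)(C)C(C)(C)C)[C@H](CO[Si](C)(C)C(C)(C)C)Oc2ccc(/C=C/CO)cc2OC)ccc1O[Si](C(C)C)(C(C)C)C(C)C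
F4 | step 13 | (E)-3-(ring A)prop-2-enyl bromide | COc1cc([C@@H](O[Si](C)(C)C(C)(C)C)[C@H](CO[Si](C)(C)C(C)(C)C)Oc2ccc(/C=C/CBr)cc2OC)ccc1O[Si](C(C)C)(C(C)C)C(C)C
F5 | step 10 | (S)-3-(tert-butyldimethylsilyloxy)-1-[3-methoxy-4-(triisopropylsilyloxy)phenyl]-2-{2-methoxy-4-[(E)-prop-1-enyl]phenoxy}propan-1-one | COc1cc(C(=O)[C@H](CO[Si](C)(C)C(C)(C)C)Oc2ccc(/C=C/C)cc2OC)ccc1O[Si](C(C)C)(C(C)C)C(C)C
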